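## The problem

Compound 24 (CNP0264591.0) is an achiral, trimeric acylphloroglucinol. A 2,4,6-trihydroxybutyrophenone core (ring A) carries at C3 and C5 a methylene bridge to a 3-butanoyl-2,4-dihydroxy-6-methoxy-5-methylphenyl side ring. There is no stereocentre, so nothing has to be controlled in space. The difficulty is regiochemical: all three benzene rings are hexasubstituted, and nine oxygen atoms must end up as seven free hydroxyls and exactly two methyl ethers (the side-ring oxygens para to the ketones). The doubly activated diarylmethane links are the fragile part, because strong acid or an electrophile can attack the bridge-bearing ring carbons and expel a stabilised benzylic cation; the free polyphenol is also sensitive to base and air, so the hydroxyls should be unveiled last. Each ring needs one butanoyl group, and a ketone cannot be carried through acetylide or ketene chemistry, so acylation has to come late and must find a single open position on each ring. Ring A offers the decisive feature: its carbons alternate between oxygen-bearing (C2, C4, C6) and carbon-bearing (C1, C3, C5), and the C4 oxygen sits between the two bridge carbons C3 and C5. A cyclobutenone–ynol ether benzannulation writes exactly this pattern: C4 arrives as a free hydroxyl from a ketene carbon, C3 and C5 arrive carrying the benzylic arms, C2 and C6 arrive as alkyl ethers, and C1 is left as C–H. The C2 and C6 ethers lie ortho to the later C1 ketone and can be released by carbonyl-assisted cleavage, whereas the C4 oxygen, which has no such help, is the one the annulation delivers unprotected.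

## Retrosynthesis

**24 to 23.** Six O–alkyl bonds are cut: the O–CH3 bonds at C2' and C4' of each side ring and at C6 of ring A, and the O–C2H5 bond at C2 of ring A. All six flank a ketone. More labile protecting groups on the side rings would require the three oxygens of a methylated triphenol to be told apart before either fragment is made, and they would not survive the Lewis acid of the acylation. With all-methyl side rings both fragments come from one commercial arene, and the ortho relationship to the ketones supplies the differentiation. Hexaether 23 has no free ortho-hydroxy ketone and should be a stable compound. The forward step must cleave six ortho ethers and leave the two para methoxy groups.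

**23 to 21.** The three aryl–carbonyl bonds are cut. Acylating earlier would mean carrying ketones through acetylide and ketene chemistry. Phenol 21 has exactly three aromatic C–H positions, each between two alkoxy groups, so there is no regiochemical choice. The forward step must acylate three hindered positions without electrophilic attack at the bridge-bearing carbons; the phenol is esterified on the way, giving tetrabutanoyl ester 22, and is freed again by methanolysis.

**21 to 11 and 16.** The C3–C4 and C1–C2 bonds of ring A are cut. Building ring A by two electrophilic benzylations of a preformed symmetrical core would pass twice through the labile benzylic cations and would offer no way to leave only the C4 oxygen free. The benzannulation places all six substituents in one operation. The precursors, cyclobutenone 11 (C17) and methoxyalkyne 16 (C14), are of similar size, carry the same aryl group, and contain no ring A. The forward step needs a regioselective [2+2] addition and partners that survive heating.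

**16 to 12 and 13.** The propargylic C–C bond between the benzylic CH2 and the alkyne is cut, giving benzylic chloride 15 (from alcohol 12, itself from aldehyde 3) and acetylide 14 (from chloroacetal 13). Routes that form the ynol ether by elimination would have to eliminate away from the benzylic position, which is the wrong direction. The forward step must capture 15 before it ionises.

**11 to 7 and 8.** The two ring bonds formed in a ketene–alkyne [2+2] addition are cut, leading to ketene 10, acid chloride 9 and acid 7, with ethoxyacetylene 8 as the partner. Alkylating a preformed 3-ethoxycyclobutenone at C4 would require an antiaromatic dienolate. Acid 7 goes back through cinnamic acid 6 to aldehyde 3 and malonic acid 4. The forward step needs ketene 10 to add to 8 faster than it dimerises.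

**3 to 1.** The aryl–CHO bond is cut. Both fragments diverge from aldehyde 3, and the two open positions of arene 1 are equivalent, so formylation has one possible outcome.

## Roads not taken

**Alternative 1:** The cut runs through both side rings, between the methyl-bearing carbon and the neighbouring hydroxyl-bearing carbon. The precursor A1 has ring A complete, with its butanoyl group and three benzyl ethers, and each bridge ends in a methyl 3,5-dioxoheptanoate chain attached through C2. In the forward step NaOMe in hot methanol would induce a two-fold Claisen cyclisation with aromatisation to A2.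

- Merits: the closure mimics polyketide biosynthesis. The side rings arrive as free triols, so after C-butanoylation the oxygens can be told apart by para-selective O-methylation of an acylphloroglucinol, and ring A is freed by hydrogenolysis. In this respect it is better than the chosen plan, which depends on a selective ether cleavage in step 9.
- Weak points: 3,5-dioxo esters under base tend to lactonise through the enol oxygen or to close by aldol modes instead of C-acylating, and the desired mode must win twice in one molecule. A1 is a mixture of tautomers and epimers. Making it requires a fully substituted ring A to be built first and then alkylated twice with a dioxoheptanoate dianion. A2 carries two unprotected, very electron-rich triphenol rings on acid-labile bridges.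
- Comparison: the chosen plan offers a key step of a well-known reaction type, two fragments from one aldehyde, and far fewer steps.

**Alternative 2:** The cut removes the C1–carbonyl bond and the C2–O bond of ring A together. A5 is traced to the ortho-silyl aryl triflate A3 and butanoic acid A4. CsF would release the aryne from A3; the carboxylate oxygen adds at the aryne carbon remote from the benzyloxy group, and the resulting aryl anion takes the acyl group from oxygen to give the ortho-hydroxy ketone A5.

- Merits: ketone and neighbouring hydroxyl are installed on ring A in one step with predictable orientation. Ring A needs no Friedel–Crafts acylation, and its other two oxygens are benzyl ethers. For ring A this is cleaner than the chosen plan.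
- Weak points: A3 is itself a hexasubstituted benzene with five different substituents, and its synthesis would be at least as long as the whole chosen route. The aryne is flanked on both sides, so addition is hindered and ene-type reactions with the benzylic hydrogens compete. Addition of an acid to an aryne can also stop at the aryl ester. The side rings would still need butanoylation and the same ortho-selective demethylation.
- Comparison: the weakest point of the chosen plan is not removed, and the chosen plan makes ring A from simple fragments.

**Alternative 3:** The cut removes all three C–O bonds of ring A. A8 is traced to the trifluoro ketone A6 and sodium benzyloxide A7, of formula NaOCH2Ph, by three successive nucleophilic aromatic substitutions.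

- Merits: the ring A core would come from a cheap symmetrical fluoroarene whose C–H positions, each between two fluorines, can be metalated one after another, so the regiochemistry is trivial. All three ring A oxygens are benzyl ethers and fall by hydrogenolysis. On paper this is shorter for ring A than the chosen plan.
- Weak points: only the first displacement is well activated. Each alkoxy group that enters deactivates the ring, the two benzyl groups donate and hinder, and the ketone has α-hydrogens, so the alkoxide can enolise it and switch off the activation. The last substitution would need forcing conditions that endanger the bridges. The side rings again need butanoylation and selective demethylation.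
- Comparison: the chosen plan offers a ring-forming step that does not depend on a falling activation gradient.

Key step: step 7

Assumption: the target has no stereocentre; cyclobutenone 11 is made and used as the racemate because its single stereocentre is lost when ring A aromatises.

## Route

**Step 1**
Reactants: 1 2,4,6-trimethoxytoluene
Product: 3 2,4,6-trimethoxy-3-methylbenzaldehyde, via aryliminium chloride 2 (not isolated)
Conditions: POCl3 (1.2 equiv), DMF, 0 to 60 °C; then ice-water
Reagents that add atoms: N,N-dimethylformamide, CN(C)C=O; water, O
Why: Vilsmeier–Haack formylation; the two open ring positions are equivalent and the first formyl group deactivates the ring against a second.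

**Step 2**
Reactants: 3 2,4,6-trimethoxy-3-methylbenzaldehyde; 4 malonic acid
Product: 6 (2E)-3-(2,4,6-trimethoxy-3-methylphenyl)prop-2-enoic acid, via arylidenemalonic acid 5 (not isolated)
Conditions: pyridine, piperidine (cat.), 95 °C
Reagents that add atoms: none
Why: Knoevenagel–Doebner condensation with decarboxylation; the E alkene is the thermodynamic product and its geometry is removed in step 3.

**Step 3**
Reactants: 6 (2E)-3-(2,4,6-trimethoxy-3-methylphenyl)prop-2-enoic acid
Product: 7 3-(2,4,6-trimethoxy-3-methylphenyl)propanoic acid
Conditions: H2 (1 atm), Pd/C, EtOAc, rt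
Reagents that add atoms: none
Why: catalytic hydrogenation of a cinnamic acid; the methoxyarene and the acid are inert.

**Step 4**
Reactants: 7 3-(2,4,6-trimethoxy-3-methylphenyl)propanoic acid; 8 ethoxyacetylene
Product: 11 racemic 3-ethoxy-4-[(2,4,6-trimethoxy-3-methylphenyl)methyl]cyclobut-2-en-1-one, via acid chloride 9 (not isolated), via alkylketene 10 (not isolated)
Conditions: Me2C=C(Cl)NMe2 (1.1 equiv), CH2Cl2, 0 °C to rt; then added slowly to 8 (3 equiv), Et3N (1.5 equiv), Et2O, rt
Reagents that add atoms: none
Why: dehydrochlorination of 9 gives ketene 10, which undergoes the known [2+2] cycloaddition with ethoxyacetylene (ketene carbonyl carbon to the alkyne CH carbon) to give a 3-ethoxycyclobutenone. The neutral chloroenamine spares the electron-rich ring. C4 is formed racemic and is erased in step 7.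

**Step 5**
Reactants: 3 2,4,6-trimethoxy-3-methylbenzaldehyde
Product: 12 (2,4,6-trimethoxy-3-methylphenyl)methanol
Conditions: NaBH4, MeOH, 0 °C; neutral work-up
Reagents that add atoms: none
Why: hydride reduction of an aryl aldehyde; acid is avoided because the electron-rich benzylic alcohol ionises easily.

**Step 6**
Reactants: 12 (2,4,6-trimethoxy-3-methylphenyl)methanol; 13 chloroacetaldehyde dimethyl acetal
Product: 16 1,3,5-trimethoxy-2-(3-methoxyprop-2-yn-1-yl)-4-methylbenzene, via lithium methoxyacetylide 14 (not isolated), via benzylic chloride 15 (not isolated)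
Conditions: 13, LiNEt2 (3.0 equiv per 13, from Et2NH and n-BuLi), THF, 0 °C; 12, SOCl2, pyridine, Et2O, −20 °C, cold filtration; filtrate added to 14 (2 equiv), DMPU, −40 °C to rt
Reagents that add atoms: none
Why: double elimination from the chloroacetal gives the alkoxyacetylide (known preparation of 1-alkoxyalkynes), and C-alkylation by a benzylic halide is a standard acetylide substitution. Chloride 15 is made cold under base and consumed at once, and no excess amide is left to isomerise the product to an allene.

**Step 7**
Reactants: 11 racemic 3-ethoxy-4-[(2,4,6-trimethoxy-3-methylphenyl)methyl]cyclobut-2-en-1-one; 16 1,3,5-trimethoxy-2-(3-methoxyprop-2-yn-1-yl)-4-methylbenzene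
Product: 21 3-ethoxy-5-methoxy-2,6-bis[(2,4,6-trimethoxy-3-methylphenyl)methyl]phenol, via vinylketene 17 (not isolated), via alkenylcyclobutenone 18 (not isolated), via dienylketene 19 (not isolated), via cyclohexadienone 20 (not isolated)
Conditions: 11 (1.3 equiv), 16 (1.0 equiv), toluene, 80 °C then 110 °C, argon
Reagents that add atoms: none
Why: Danheiser benzannulation of a cyclobutenone with an alkoxyalkyne. Conrotatory four-electron opening of 11 gives vinylketene 17, whose ketene C=C bond adds 16 in a [2+2] cycloaddition to give 18; this forms the C3–C4 and C1–C2 bonds of ring A. Reversible four-electron opening of 18 gives dienylketene 19; the isomer with a cis central double bond closes ring A by a thermal disrotatory six-electron electrocyclisation that rejoins the ketene carbon (C4) to the benzyl-bearing alkene terminus (C5), and dienone 20 tautomerises irreversibly to phenol 21. The closest known reaction type is the thermal benzannulation of cyclobutenones with 1-alkoxy- or 1-siloxyalkynes; the 3-alkoxy group on the four-membered ring is a less common variation, but 3-ethoxycyclobutenones are known to open to vinylketenes below 100 °C. The one selectivity required is the orientation of the [2+2] step, and the polarisation of 16 secures it: its benzyl-bearing carbon is the nucleophilic terminus and bonds to the electrophilic ketene carbon, so both benzyl groups flank the new hydroxyl and both alkoxy groups flank the remaining C–H. No stereocentre is created; the stereocentre of 11 and the alkene geometries of 17 to 19 disappear on aromatisation. A methyl ynol ether has no β-hydrogen for retro-ene loss of an alkene, so 16 survives the temperature at which 11 opens.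

**Step 8**
Reactants: 21 3-ethoxy-5-methoxy-2,6-bis[(2,4,6-trimethoxy-3-methylphenyl)methyl]phenol
Product: 23 1-{3,5-bis[(3-butanoyl-2,4,6-trimethoxy-5-methylphenyl)methyl]-2-ethoxy-4-hydroxy-6-methoxyphenyl}butan-1-one, via tetrabutanoyl ester 22 (not isolated)
Conditions: PrCOCl (5 equiv), TiCl4 (5 equiv), CH2Cl2, −40 to 0 °C; aqueous work-up; then K2CO3 (2 equiv), MeOH, rt
Reagents that add atoms: butanoyl chloride, CCCC(Cl)=O
Why: Friedel–Crafts acylation at the only three aromatic C–H positions, each activated by two flanking alkoxy groups. Excess reagent also esterifies the hindered phenol to give ester 22, and methanolysis with K2CO3 returns the phenol without touching aryl ketones or ethers.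

**Step 9**
Reactants: 23 1-{3,5-bis[(3-butanoyl-2,4,6-trimethoxy-5-methylphenyl)methyl]-2-ethoxy-4-hydroxy-6-methoxyphenyl}butan-1-one
Product: 24 1-{3,5-bis[(3-butanoyl-2,4-dihydroxy-6-methoxy-5-methylphenyl)methyl]-2,4,6-trihydroxyphenyl}butan-1-one
Conditions: BBr3 (7 equiv), CH2Cl2, −78 to 0 °C; then ice-water
Reagents that add atoms: none
Why: carbonyl-directed Lewis acid ether cleavage. Each ketone binds boron and delivers it through six-membered chelates to its two flanking alkoxy groups, so five methyl ethers and the ethyl ether fall at low temperature. The two methoxy groups para to a ketone have no such assistance and sit on rings made electron-poor by the boron-bound carbonyl, and the reaction is stopped cold before they react.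

## Compound list

1 | 2,4,6-trimethoxytoluene (1,3,5-trimethoxy-2-methylbenzene) | COc1cc(OC)c(C)c(OC)c1 | starting material
2 | N-methyl-N-[(2,4,6-trimethoxy-3-methylphenyl)methylidene]methanaminium chloride | C[N+](C)=Cc1c(OC)cc(OC)c(C)c1OC.[Cl-] | intermediate (not isolated)
3 | 2,4,6-trimethoxy-3-methylbenzaldehyde | O=Cc1c(OC)cc(OC)c(C)c1OC | intermediate
4 | malonic acid | OC(=O)CC(=O)O | starting material
5 | 2-[(2,4,6-trimethoxy-3-methylphenyl)methylidene]propanedioic acid | OC(=O)C(=Cc1c(OC)cc(OC)c(C)c1OC)C(=O)O | intermediate (not isolated)
6 | (2E)-3-(2,4,6-trimethoxy-3-methylphenyl)prop-2-enoic acid | OC(=O)/C=C/c1c(OC)cc(OC)c(C)c1OC | intermediate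
7 | 3-(2,4,6-trimethoxy-3-methylphenyl)propanoic acid | OC(=O)CCc1c(OC)cc(OC)c(C)c1OC | intermediate
8 | ethoxyacetylene (ethoxyethyne) | CCOC#C | starting material
9 | 3-(2,4,6-trimethoxy-3-methylphenyl)propanoyl chloride | ClC(=O)CCc1c(OC)cc(OC)c(C)c1OC | intermediate (not isolated)
10 | 3-(2,4,6-trimethoxy-3-methylphenyl)prop-1-en-1-one (alkylketene) | O=C=CCc1c(OC)cc(OC)c(C)c1OC | intermediate (not isolated)
11 | racemic 3-ethoxy-4-[(2,4,6-trimethoxy-3-methylphenyl)methyl]cyclobut-2-en-1-one | CCOC1=CC(=O)C1Cc1c(OC)cc(OC)c(C)c1OC | intermediate
12 | (2,4,6-trimethoxy-3-methylphenyl)methanol | OCc1c(OC)cc(OC)c(C)c1OC | intermediate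
13 | chloroacetaldehyde dimethyl acetal (2-chloro-1,1-dimethoxyethane) | COC(CCl)OC | starting material
14 | lithium methoxyacetylide (lithium 2-methoxyethyn-1-ide) | [Li+].[C-]#COC | intermediate (not isolated)
15 | 2-(chloromethyl)-1,3,5-trimethoxy-4-methylbenzene | ClCc1c(OC)cc(OC)c(C)c1OC | intermediate (not isolated)
16 | 1,3,5-trimethoxy-2-(3-methoxyprop-2-yn-1-yl)-4-methylbenzene | COC#CCc1c(OC)cc(OC)c(C)c1OC | intermediate
17 | (3Z)-3-ethoxy-5-(2,4,6-trimethoxy-3-methylphenyl)penta-1,3-dien-1-one | O=C=C/C(OCC)=C/Cc1c(OC)cc(OC)c(C)c1OC | intermediate (not isolated)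
18 | racemic 4-[(1Z)-1-ethoxy-3-(2,4,6-trimethoxy-3-methylphenyl)prop-1-en-1-yl]-3-methoxy-2-[(2,4,6-trimethoxy-3-methylphenyl)methyl]cyclobut-2-en-1-one | O=C1C(Cc2c(OC)cc(OC)c(C)c2OC)=C(OC)C1/C(OCC)=C/Cc1c(OC)cc(OC)c(C)c1OC | intermediate (not isolated)
19 | (3E,5Z)-5-ethoxy-3-methoxy-7-(2,4,6-trimethoxy-3-methylphenyl)-2-[(2,4,6-trimethoxy-3-methylphenyl)methyl]hepta-1,3,5-trien-1-one | O=C=C(Cc1c(OC)cc(OC)c(C)c1OC)/C(OC)=C\C(OCC)=C\Cc1c(OC)cc(OC)c(C)c1OC | intermediate (not isolated)
20 | racemic 5-ethoxy-3-methoxy-2,6-bis[(2,4,6-trimethoxy-3-methylphenyl)methyl]cyclohexa-2,4-dien-1-one | O=C1C(Cc2c(OC)cc(OC)c(C)c2OC)=C(OC)C=C(OCC)C1Cc1c(OC)cc(OC)c(C)c1OC | intermediate (not isolated)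
21 | 3-ethoxy-5-methoxy-2,6-bis[(2,4,6-trimethoxy-3-methylphenyl)methyl]phenol | Oc1c(Cc2c(OC)cc(OC)c(C)c2OC)c(OC)cc(OCC)c1Cc1c(OC)cc(OC)c(C)c1OC | intermediate
22 | 4-butanoyl-3-ethoxy-5-methoxy-2,6-bis[(3-butanoyl-2,4,6-trimethoxy-5-methylphenyl)methyl]phenyl butanoate | CCCC(=O)Oc1c(Cc2c(OC)c(C(=O)CCC)c(OC)c(C)c2OC)c(OC)c(C(=O)CCC)c(OCC)c1Cc1c(OC)c(C(=O)CCC)c(OC)c(C)c1OC | intermediate (not isolated)
23 | 1-{3,5-bis[(3-butanoyl-2,4,6-trimethoxy-5-methylphenyl)methyl]-2-ethoxy-4-hydroxy-6-methoxyphenyl}butan-1-one | CCCC(=O)c1c(OCC)c(Cc2c(OC)c(C(=O)CCC)c(OC)c(C)c2OC)c(O)c(Cc2c(OC)c(C(=O)CCC)c(OC)c(C)c2OC)c1OC | intermediate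
24 | 1-{3,5-bis[(3-butanoyl-2,4-dihydroxy-6-methoxy-5-methylphenyl)methyl]-2,4,6-trihydroxyphenyl}butan-1-one (CNP0264591.0) | CCCC(=O)c1c(O)c(Cc2c(O)c(C(=O)CCC)c(O)c(C)c2OC)c(O)c(Cc2c(O)c(C(=O)CCC)c(O)c(C)c2OC)c1O | target

## Step count and least certain steps

Total step count: 9 (telescoped operations counted as one step each). Longest linear sequence: 7 steps (steps 1, 2, 3, 4, 7, 8, 9); the alkyne branch (steps 1, 5, 6) joins at step 7.

**Step 7 (key step).** The donor-substituted vinylketene 17 may add to the ynol ether too slowly, so that the ketene is lost to oligomerisation or to acylation of the product phenol while acid-sensitive 16 degrades at the temperature needed to open 11. The fallback generates the same ketene at room temperature by a different reaction; it sets out from acid 7 and rejoins the route at phenol 21. Acid 7 would be activated with 1,1'-carbonyldiimidazole and condensed with potassium ethyl malonate (MgCl2, Et3N) to give ethyl 3-oxo-5-(2,4,6-trimethoxy-3-methylphenyl)pentanoate F1. Triethyl orthoformate with catalytic acid would give the enol ether ethyl (2E)-3-ethoxy-5-(2,4,6-trimethoxy-3-methylphenyl)pent-2-enoate F2. Saponification (NaOH, aqueous ethanol) would give (2E)-3-ethoxy-5-(2,4,6-trimethoxy-3-methylphenyl)pent-2-enoic acid F3, and Me2C=C(Cl)NMe2 would convert it into (2E)-3-ethoxy-5-(2,4,6-trimethoxy-3-methylphenyl)pent-2-enoyl chloride F4. Slow addition of F4 to Et3N and an excess of 16 in toluene should form ketene 17 by 1,4-dehydrochlorination, in low stationary concentration and in the presence of its trap. Warming then carries 18, 19 and 20 through to 21 as before.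

**Step 6.** The benzylic chloride 15 may ionise and alkylate the free ring position of a second molecule before the acetylide captures it, and residual strong base may isomerise the product to an allene. The fallback replaces the alkylation by ester homologation to a siloxyalkyne; it sets out from arene 1 and returns at phenol 21. Friedel–Crafts acylation of 1 with ethyl chlorooxoacetate (TiCl4, CH2Cl2, low temperature) would give ethyl oxo(2,4,6-trimethoxy-3-methylphenyl)acetate F5. Ionic hydrogenation (Et3SiH, CF3CO2H) would give ethyl (2,4,6-trimethoxy-3-methylphenyl)acetate F6. Kowalski-type homologation (dibromomethyllithium from CH2Br2 and lithium 2,2,6,6-tetramethylpiperidide, then n-BuLi) would give the lithium ynolate, trapped on oxygen with chlorotri(propan-2-yl)silane as tri(propan-2-yl){[3-(2,4,6-trimethoxy-3-methylphenyl)prop-1-yn-1-yl]oxy}silane F7. Heating F7 with 11 as in step 7 should give 3-ethoxy-2,6-bis[(2,4,6-trimethoxy-3-methylphenyl)methyl]-5-{[tri(propan-2-yl)silyl]oxy}phenol F8. n-Bu4NF would release 5-ethoxy-2,4-bis[(2,4,6-trimethoxy-3-methylphenyl)methyl]benzene-1,3-diol F9. Mitsunobu etherification with methanol (PPh3, diisopropyl azodicarboxylate) should methylate only the hydroxyl that has a free ortho position, since the one between the two benzyl groups is too hindered; this gives 21.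

**Step 8.** The acylium ion may attack the bridge-bearing ring carbons with loss of a stabilised benzylic cation (bridge scission and scrambling), and the hindered ring A position may acylate incompletely. The fallback avoids strong Lewis acid; it sets out from 21 and returns at 23. Threefold Vilsmeier–Haack formylation (POCl3, DMF), the mild electrophile already used in step 1, would give 2-ethoxy-3,5-bis[(3-formyl-2,4,6-trimethoxy-5-methylphenyl)methyl]-4-hydroxy-6-methoxybenzaldehyde F10. Excess n-PrMgCl (one equivalent is consumed by the phenol) would give 1-{2-ethoxy-4-hydroxy-3,5-bis{[3-(1-hydroxybutyl)-2,4,6-trimethoxy-5-methylphenyl]methyl}-6-methoxyphenyl}butan-1-ol F11 as a mixture of diastereomers. MnO2 would oxidise the three benzylic alcohols to 23.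

**Step 9.** Cleavage may overrun and remove the two para methoxy groups, which are twisted out of conjugation by their two ortho neighbours, or it may stall after the first ortho ether of each ketone. BBr3 is chosen over the more ortho-selective BCl3 because the second ether next to each ketone and the ethyl ether would be expected to resist the weaker reagent. The fallback gives up selective cleavage in favour of selective re-methylation; it sets out from ester 22 (isolated instead of being methanolysed) and returns at 24. Excess BBr3 at room temperature would cleave all eight ethers and should leave the aryl butanoate in place, giving 4-butanoyl-2,6-bis[(3-butanoyl-2,4,6-trihydroxy-5-methylphenyl)methyl]-3,5-dihydroxyphenyl butanoate F12. The only hydroxyls of F12 not ortho to a ketone are the two para hydroxyls of the side rings, which are the most acidic and least hydrogen-bonded. Trimethylsilyldiazomethane in methanol/toluene should methylate these selectively to 4-butanoyl-2,6-bis[(3-butanoyl-2,4-dihydroxy-6-methoxy-5-methylphenyl)methyl]-3,5-dihydroxyphenyl butanoate F13. Methanolysis of the butanoate (K2CO3, MeOH, argon) would then give 24.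

## Further compounds

F1 | step 7 | ethyl 3-oxo-5-(2,4,6-trimethoxy-3-methylphenyl)pentanoate | CCOC(=O)CC(=O)CCc1c(OC)cc(OC)c(C)c1OC
F2 | step 7 | ethyl (2E)-3-ethoxy-5-(2,4,6-trimethoxy-3-methylphenyl)pent-2-enoate | CCOC(=O)/C=C(/OCC)CCc1c(OC)cc(OC)c(C)c1OC
F3 | step 7 | (2E)-3-ethoxy-5-(2,4,6-trimethoxy-3-methylphenyl)pent-2-enoic acid | OC(=O)/C=C(/OCC)CCc1c(OC)cc(OC)c(C)c1OC
F4 | step 7 | (2E)-3-ethoxy-5-(2,4,6-trimethoxy-3-methylphenyl)pent-2-enoyl chloride | ClC(=O)/C=C(/OCC)CCc1c(OC)cc(OC)c(C)c1OC
F5 | step 6 | ethyl oxo(2,4,6-trimethoxy-3-methylphenyl)acetate | CCOC(=O)C(=O)c1c(OC)cc(OC)c(C)c1OC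
F6 | step 6 | ethyl (2,4,6-trimethoxy-3-methylphenyl)acetate | CCOC(=O)Cc1c(OC)cc(OC)c(C)c1OC
F7 | step 6 | tri(propan-2-yl){[3-(2,4,6-trimethoxy-3-methylphenyl)prop-1-yn-1-yl]oxy}silane | CC(C)[Si](OC#CCc1c(OC)cc(OC)c(C)c1OC)(C(C)C)C(C)C
F8 | step 6 | 3-ethoxy-2,6-bis[(2,4,6-trimethoxy-3-methylphenyl)methyl]-5-{[tri(propan-2-yl)silyl]oxy}phenol | Oc1c(Cc2c(OC)cc(OC)c(C)c2OC)c(O[Si](C(C)C)(C(C)C)C(C)C)cc(OCC)c1Cc1c(OC)cc(OC)c(C)c1OC
F9 | step 6 | 5-ethoxy-2,4-bis[(2,4,6-trimethoxy-3-methylphenyl)methyl]benzene-1,3-diol | Oc1c(Cc2c(OC)cc(OC)c(C)c2OC)c(O)cc(OCC)c1Cc1c(OC)cc(OC)c(C)c1OC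
F10 | step 8 | 2-ethoxy-3,5-bis[(3-formyl-2,4,6-trimethoxy-5-methylphenyl)methyl]-4-hydroxy-6-methoxybenzaldehyde | O=Cc1c(OCC)c(Cc2c(OC)c(C=O)c(OC)c(C)c2OC)c(O)c(Cc2c(OC)c(C=O)c(OC)c(C)c2OC)c1OC
F11 | step 8 | 1-{2-ethoxy-4-hydroxy-3,5-bis{[3-(1-hydroxybutyl)-2,4,6-trimethoxy-5-methylphenyl]methyl}-6-methoxyphenyl}butan-1-ol (mixture of diastereomers) | CCCC(O)c1c(OCC)c(Cc2c(OC)c(C(O)CCC)c(OC)c(C)c2OC)c(O)c(Cc2c(OC)c(C(O)CCC)c(OC)c(C)c2OC)c1OC
F12 | step 9 | 4-butanoyl-2,6-bis[(3-butanoyl-2,4,6-trihydroxy-5-methylphenyl)methyl]-3,5-dihydroxyphenyl butanoate | CCCC(=O)Oc1c(Cc2c(O)c(C(=O)CCC)c(O)c(C)c2O)c(O)c(C(=O)CCC)c(O)c1Cc1c(O)c(C(=O)CCC)c(O)c(C)c1O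
F13 | step 9 | 4-butanoyl-2,6-bis[(3-butanoyl-2,4-dihydroxy-6-methoxy-5-methylphenyl)methyl]-3,5-dihydroxyphenyl butanoate | CCCC(=O)Oc1c(Cc2c(O)c(C(=O)CCC)c(O)c(C)c2OC)c(O)c(C(=O)CCC)c(O)c1Cc1c(O)c(C(=O)CCC)c(O)c(C)c1OC
A1 | alternative 1 | dimethyl 2,2'-{[2,4,6-tris(benzyloxy)-5-butanoyl-1,3-phenylene]bis(methylene)}bis(3,5-dioxoheptanoate) (mixture of stereoisomers) | CCCC(=O)c1c(OCc2ccccc2)c(CC(C(=O)OC)C(=O)CC(=O)CC)c(OCc2ccccc2)c(CC(C(=O)OC)C(=O)CC(=O)CC)c1OCc1ccccc1
A2 | alternative 1 | 1-{2,4,6-tris(benzyloxy)-3,5-bis[(2,4,6-trihydroxy-3-methylphenyl)methyl]phenyl}butan-1-one | CCCC(=O)c1c(OCc2ccccc2)c(Cc2c(O)cc(O)c(C)c2O)c(OCc2ccccc2)c(Cc2c(O)cc(O)c(C)c2O)c1OCc1ccccc1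
A3 | alternative 2 | 3,5-bis(benzyloxy)-2,4-bis[(2,4,6-trimethoxy-3-methylphenyl)methyl]-6-(trimethylsilyl)phenyl trifluoromethanesulfonate | C[Si](C)(C)c1c(OS(=O)(=O)C(F)(F)F)c(Cc2c(OC)cc(OC)c(C)c2OC)c(OCc2ccccc2)c(Cc2c(OC)cc(OC)c(C)c2OC)c1OCc1ccccc1
A4 | alternative 2 | butanoic acid | CCCC(=O)O
A5 | alternative 2 | 1-{4,6-bis(benzyloxy)-2-hydroxy-3,5-bis[(2,4,6-trimethoxy-3-methylphenyl)methyl]phenyl}butan-1-one | CCCC(=O)c1c(O)c(Cc2c(OC)cc(OC)c(C)c2OC)c(OCc2ccccc2)c(Cc2c(OC)cc(OC)c(C)c2OC)c1OCc1ccccc1
A6 | alternative 3 | 1-{2,4,6-trifluoro-3,5-bis[(2,4,6-trimethoxy-3-methylphenyl)methyl]phenyl}butan-1-one | CCCC(=O)c1c(F)c(Cc2c(OC)cc(OC)c(C)c2OC)c(F)c(Cc2c(OC)cc(OC)c(C)c2OC)c1F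
A7 | alternative 3 | sodium benzyloxide (sodium phenylmethanolate) | [Na+].[O-]Cc1ccccc1
A8 | alternative 3 | 1-{2,4,6-tris(benzyloxy)-3,5-bis[(2,4,6-trimethoxy-3-methylphenyl)methyl]phenyl}butan-1-one | CCCC(=O)c1c(OCc2ccccc2)c(Cc2c(OC)cc(OC)c(C)c2OC)c(OCc2ccccc2)c(Cc2c(OC)cc(OC)c(C)c2OC)c1OCc1ccccc1
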